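**Plan**

- Retrosynthesis cuts, in order: the C9–O ester bond (p-coumaric acid), the C5 oxidation level (CH2 back to lactol), the C4–C5 and O1–C5 bonds together (carbon monoxide), the C7'–aryl bond (Heck) and the C2–C3 bond (allylboration).
- Enabling feature: in ring O1–C2(aryl)–C3(C9H2O)–C4(C7'H2Ar)–C5H2, C5 is a bare OCH2 bonded only to O1 and C4. In the ring-opened form the C2 hydroxyl is homoallylic to a C4=C7' styrene, so C5 can be CO delivered to C4 by that hydroxyl.
- Forward: the open chain is built first (vanillin-derived aldehyde plus a four-carbon bis(boronate), then arylation at C7'). The only ring, the oxolane, closes in the hydroformylation; reduction, desilylation and esterification finish.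
- Stereochemistry: C2 (S) and C3 (S) come from a phosphoric-acid-controlled Si-face addition of the (Z)-allylboronate (syn). C4 (R) comes from the chelate and from equilibration trans to C3. Both E-alkenes come from the Heck step and from the acid used.

Key step: step 7

Remark: the target is taken as drawn, (2S,3S,4R), with the C2 aryl and C9 cis and C9 and the C4 benzyl trans; ring atoms are O1, C2 (aryl), C3 (bears C9), C4 (bears benzylic C7'), C5.
Remark: (S)-TRIP is taken as the enantiomer that delivers the allyl unit of pinacol allylboronates to the Si face of aryl aldehydes; if the sense is the opposite, the mirror-image acid is used.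

**Route**

Step 1
Reactants: 1 vanillin
Product: 2 3-methoxy-4-(triisopropylsilyloxy)benzaldehyde
Conditions: TIPSCl, imidazole, DMF, rt
Reagents that add atoms: triisopropylsilyl chloride, CC(C)[Si](Cl)(C(C)C)C(C)C
Why: Silylation of a phenol; the aryl TIPS ether is chosen because it should survive the alkaline peroxide, amine bases and Lewis acid used later and still be cleaved by fluoride at the end.

Step 2
Reactants: 3 buta-1,3-diene; 4 bis(pinacolato)diboron
Product: 5 (Z)-1,4-bis(4,4,5,5-tetramethyl-1,3,2-dioxaborolan-2-yl)but-2-ene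
Conditions: Pt(PPh3)4 (3 mol%), toluene, 80 °C, sealed vessel
Reagents that add atoms: none
Why: Platinum-catalysed 1,4-diboration of a 1,3-diene; B–B oxidative addition, insertion of the s-cis diene to a π-allyl platinum boryl and reductive elimination should give the Z isomer.

Step 3
Reactants: 2 3-methoxy-4-(triisopropylsilyloxy)benzaldehyde; 5 (Z)-1,4-bis(pinacolboryl)but-2-ene
Product: 7 (1S,2S)-2-ethenyl-1-[3-methoxy-4-(triisopropylsilyloxy)phenyl]propane-1,3-diol, via O-borylated homoallyl boronate 6 (not isolated)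
Conditions: (S)-TRIP [(S)-3,3'-bis(2,4,6-triisopropylphenyl)-1,1'-binaphthyl-2,2'-diyl hydrogen phosphate] (5 mol%), 4 Å MS, toluene, −30 °C; then 30% H2O2, 2 M NaOH, THF, 0 °C
Reagents that add atoms: hydrogen peroxide, OO
Why: Chiral phosphoric acid-catalysed allylboration through a closed chair transition state, in which the acid bound to a boronate oxygen exposes the Si face of the aldehyde (C2, S) and the (Z)-CH2B(pin) arm sits axial so that C3 forms syn to the hydroxyl, followed by alkaline peroxide oxidation of the primary C–B bond to the C9 alcohol.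

Step 4
Reactants: 7 (1S,2S)-2-ethenyl-1-[3-methoxy-4-(triisopropylsilyloxy)phenyl]propane-1,3-diol
Product: 8 (1S,2S)-2-[(tert-butyldimethylsilyloxy)methyl]-1-[3-methoxy-4-(triisopropylsilyloxy)phenyl]but-3-en-1-ol
Conditions: TBSCl (1.05 equiv), imidazole, CH2Cl2, 0 °C
Reagents that add atoms: tert-butyldimethylsilyl chloride, CC(C)(C)[Si](C)(C)Cl
Why: Selective silylation of the primary hydroxyl of a 1,3-diol; the hindered benzylic C2 hydroxyl should stay free to carry the directing ligand later.

Step 5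
Reactants: 9 4-iodo-2-methoxyphenol
Product: 10 (4-iodo-2-methoxyphenoxy)triisopropylsilane
Conditions: TIPSCl, imidazole, DMF, rt
Reagents that add atoms: triisopropylsilyl chloride, CC(C)[Si](Cl)(C(C)C)C(C)C
Why: Silylation of a phenol, giving the same aryl protecting group as in 2 so that one fluoride step removes both.

Step 6
Reactants: 8 (1S,2S)-2-[(tert-butyldimethylsilyloxy)methyl]-1-[3-methoxy-4-(triisopropylsilyloxy)phenyl]but-3-en-1-ol; 10 (4-iodo-2-methoxyphenoxy)triisopropylsilane
Product: 11 (1S,2S,3E)-2-[(tert-butyldimethylsilyloxy)methyl]-1,4-bis[3-methoxy-4-(triisopropylsilyloxy)phenyl]but-3-en-1-ol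
Conditions: Pd(OAc)2 (5 mol%), P(o-tol)3 (10 mol%), Et3N, MeCN, 80 °C
Reagents that add atoms: none
Why: Mizoroki–Heck arylation of a monosubstituted alkene; the aryl group should add to the terminal carbon C7' and syn β-hydride elimination toward the benzylic position should give the conjugated E-styrene, leaving the tertiary allylic C3–H alone.

Step 7
Reactants: 11 (1S,2S,3E)-2-[(tert-butyldimethylsilyloxy)methyl]-1,4-bis[3-methoxy-4-(triisopropylsilyloxy)phenyl]but-3-en-1-ol; 12 carbon monoxide
Product: 15 (3R,4S,5S)-4-[(tert-butyldimethylsilyloxy)methyl]-5-[3-methoxy-4-(triisopropylsilyloxy)phenyl]-3-{[3-methoxy-4-(triisopropylsilyloxy)phenyl]methyl}oxolan-2-ol (both anomers), via substrate phosphinite 13 (not isolated), via hydroxy aldehyde 14 (not isolated)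
Conditions: Rh(acac)(CO)2 (2 mol%), Ph2POMe (20 mol%), 4 Å MS, CO/H2 (1:1, 20 bar), THF, 50 °C; then 1,8-diazabicyclo[5.4.0]undec-7-ene (DBU, 0.2 equiv), rt
Reagents that add atoms: none
Why: Proposed new method: methyl diphenylphosphinite exchanges onto the C2 hydroxyl to give phosphinite 13, whose phosphorus holds the rhodium hydride so that the C4=C7' bond inserts through a six-membered Rh–P–O–C2–C3–C4 chelate, putting rhodium on C4 and hydrogen on C7'; CO insertion, hydrogenolysis and ligand exchange then release γ-hydroxy aldehyde 14. The closest known reaction is the branched-selective hydroformylation of homoallylic alcohols, 1,2-disubstituted ones included, to γ-lactols with catalytic Ph2POMe; a β-aryl alkene carrying an allylic branch has not been shown. The oxolane closes by 5-exo-trig addition of the C2 hydroxyl to the formyl carbon (O1–C5), the C4–C5 bond having been made by the CO insertion. C4 is set first by the chelate, which should present to rhodium the alkene face anti to the C3 silyloxymethyl group, and then thermodynamically: C4 is alpha to the masked aldehyde, so DBU should bring any 3,4-cis material through ring-opened 14 to the 3,4-trans lactol, which avoids an all-cis ring, while C2 and C3 are untouched and the anomeric centre is removed in step 8. The step needs rhodium at C4 and not at the benzylic C7'; intramolecular delivery (six- against seven-membered chelate), the mild temperature and the electron-rich aryl group, which weakens the benzylic preference, are what should secure this.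

Step 8
Reactants: 15 the lactol of step 7
Product: 16 tert-butyl{[(2S,3S,4R)-2-[3-methoxy-4-(triisopropylsilyloxy)phenyl]-4-{[3-methoxy-4-(triisopropylsilyloxy)phenyl]methyl}oxolan-3-yl]methoxy}dimethylsilane
Conditions: Et3SiH (3 equiv), BF3·OEt2 (1.5 equiv), CH2Cl2, −78 °C
Reagents that add atoms: none
Why: Ionic hydrogenation of a lactol, in which BF3 ionises the anomeric hydroxyl to the cyclic oxocarbenium ion that Et3SiH reduces to C5H2; at −78 °C with the phenol capped by silicon the benzylic C2–O1 bond should not ionise, so the 2,3-cis relationship is kept.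

Step 9
Reactants: 16 the tris-silylated oxolane of step 8
Product: 17 [(2S,3S,4R)-2-(4-hydroxy-3-methoxyphenyl)-4-[(4-hydroxy-3-methoxyphenyl)methyl]oxolan-3-yl]methanol
Conditions: nBu4NF (4 equiv), AcOH (4 equiv), THF, 0 °C to rt
Reagents that add atoms: none
Why: Fluoride-induced cleavage of the two aryl TIPS ethers and the primary TBS ether; the acetic acid buffer keeps the phenols protonated so that the p-hydroxybenzylic ether at C2 should not open to a quinone methide and epimerise.

Step 10
Reactants: 17 the triol of step 9; 18 p-coumaric acid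
Product: 19 [(2S,3S,4R)-2-(4-hydroxy-3-methoxyphenyl)-4-[(4-hydroxy-3-methoxyphenyl)methyl]oxolan-3-yl]methyl (2E)-3-(4-hydroxyphenyl)prop-2-enoate
Conditions: PPh3 (1.3 equiv), DIAD (1.3 equiv), 18 (1.2 equiv), THF, 0 °C to rt
Reagents that add atoms: none
Why: Mitsunobu esterification, in which the betaine deprotonates only the carboxylic acid (far more acidic than the three phenols) and the carboxylate displaces the C9 oxyphosphonium at a primary carbon, so no phenol protection is needed and no stereocentre is touched.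

**Compound list**

1 | vanillin (4-hydroxy-3-methoxybenzaldehyde) | COc1cc(C=O)ccc1O | starting material
2 | 3-methoxy-4-(triisopropylsilyloxy)benzaldehyde | COc1cc(C=O)ccc1O[Si](C(C)C)(C(C)C)C(C)C | intermediate
3 | buta-1,3-diene | C=CC=C | starting material
4 | bis(pinacolato)diboron | CC1(C)OB(OC1(C)C)B1OC(C)(C)C(C)(C)O1 | starting material
5 | (Z)-1,4-bis(4,4,5,5-tetramethyl-1,3,2-dioxaborolan-2-yl)but-2-ene | CC1(C)OB(C/C=C\CB2OC(C)(C)C(C)(C)O2)OC1(C)C | intermediate
6 | (1S,2R)-1-[3-methoxy-4-(triisopropylsilyloxy)phenyl]-2-[(pinacolboryl)methyl]but-3-en-1-yl pinacol borate (same spatial arrangement as 7; the C2 descriptor changes with the boron substituent) | C=C[C@@H](CB1OC(C)(C)C(C)(C)O1)[C@H](OB1OC(C)(C)C(C)(C)O1)c1ccc(O[Si](C(C)C)(C(C)C)C(C)C)c(OC)c1 | intermediate (not isolated)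
7 | (1S,2S)-2-ethenyl-1-[3-methoxy-4-(triisopropylsilyloxy)phenyl]propane-1,3-diol | C=C[C@@H](CO)[C@H](O)c1ccc(O[Si](C(C)C)(C(C)C)C(C)C)c(OC)c1 | intermediate
8 | (1S,2S)-2-[(tert-butyldimethylsilyloxy)methyl]-1-[3-methoxy-4-(triisopropylsilyloxy)phenyl]but-3-en-1-ol | C=C[C@@H](CO[Si](C)(C)C(C)(C)C)[C@H](O)c1ccc(O[Si](C(C)C)(C(C)C)C(C)C)c(OC)c1 | intermediate
9 | 4-iodo-2-methoxyphenol | COc1cc(I)ccc1O | starting material
10 | (4-iodo-2-methoxyphenoxy)triisopropylsilane | COc1cc(I)ccc1O[Si](C(C)C)(C(C)C)C(C)C | intermediate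
11 | (1S,2S,3E)-2-[(tert-butyldimethylsilyloxy)methyl]-1,4-bis[3-methoxy-4-(triisopropylsilyloxy)phenyl]but-3-en-1-ol | COc1cc(/C=C/[C@@H](CO[Si](C)(C)C(C)(C)C)[C@H](O)c2ccc(O[Si](C(C)C)(C(C)C)C(C)C)c(OC)c2)ccc1O[Si](C(C)C)(C(C)C)C(C)C | intermediate
12 | carbon monoxide | [C-]#[O+] | starting material
13 | (1S,2S,3E)-2-[(tert-butyldimethylsilyloxy)methyl]-1,4-bis[3-methoxy-4-(triisopropylsilyloxy)phenyl]but-3-en-1-yl diphenylphosphinite | COc1cc(/C=C/[C@@H](CO[Si](C)(C)C(C)(C)C)[C@H](OP(c2ccccc2)c2ccccc2)c2ccc(O[Si](C(C)C)(C(C)C)C(C)C)c(OC)c2)ccc1O[Si](C(C)C)(C(C)C)C(C)C | intermediate (not isolated)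
14 | (2R,3S,4S)-3-[(tert-butyldimethylsilyloxy)methyl]-4-hydroxy-4-[3-methoxy-4-(triisopropylsilyloxy)phenyl]-2-{[3-methoxy-4-(triisopropylsilyloxy)phenyl]methyl}butanal | COc1cc(C[C@@H](C=O)[C@@H](CO[Si](C)(C)C(C)(C)C)[C@H](O)c2ccc(O[Si](C(C)C)(C(C)C)C(C)C)c(OC)c2)ccc1O[Si](C(C)C)(C(C)C)C(C)C | intermediate (not isolated)
15 | (3R,4S,5S)-4-[(tert-butyldimethylsilyloxy)methyl]-5-[3-methoxy-4-(triisopropylsilyloxy)phenyl]-3-{[3-methoxy-4-(triisopropylsilyloxy)phenyl]methyl}oxolan-2-ol (anomer mixture, one anomer drawn) | COc1cc(C[C@H]2[C@H](O)O[C@H](c3ccc(O[Si](C(C)C)(C(C)C)C(C)C)c(OC)c3)[C@@H]2CO[Si](C)(C)C(C)(C)C)ccc1O[Si](C(C)C)(C(C)C)C(C)C | intermediate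
16 | tert-butyl{[(2S,3S,4R)-2-[3-methoxy-4-(triisopropylsilyloxy)phenyl]-4-{[3-methoxy-4-(triisopropylsilyloxy)phenyl]methyl}oxolan-3-yl]methoxy}dimethylsilane | COc1cc(C[C@H]2CO[C@H](c3ccc(O[Si](C(C)C)(C(C)C)C(C)C)c(OC)c3)[C@@H]2CO[Si](C)(C)C(C)(C)C)ccc1O[Si](C(C)C)(C(C)C)C(C)C | intermediate
17 | [(2S,3S,4R)-2-(4-hydroxy-3-methoxyphenyl)-4-[(4-hydroxy-3-methoxyphenyl)methyl]oxolan-3-yl]methanol | COc1cc(C[C@H]2CO[C@H](c3ccc(O)c(OC)c3)[C@@H]2CO)ccc1O | intermediate
18 | p-coumaric acid [(2E)-3-(4-hydroxyphenyl)prop-2-enoic acid] | O=C(O)/C=C/c1ccc(O)cc1 | starting material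
19 | [(2S,3S,4R)-2-(4-hydroxy-3-methoxyphenyl)-4-[(4-hydroxy-3-methoxyphenyl)methyl]oxolan-3-yl]methyl (2E)-3-(4-hydroxyphenyl)prop-2-enoate | COc1cc(C[C@H]2CO[C@H](c3ccc(O)c(OC)c3)[C@@H]2COC(=O)/C=C/c2ccc(O)cc2)ccc1O | target

**Step count and risks**

Total: 10 steps. Longest linear sequence: 8 steps (step 1 or 2, then 3, 4, 6, 7, 8, 9, 10).

Step 7 (the proposed method). Rhodium may add to the benzylic C7' instead of C4, which would put the formyl group on the wrong carbon. Ligand exchange at the hindered C2 hydroxyl may also be too slow, leaving only undirected background reaction or alkene hydrogenation. The fallback uses known chemistry, sets out from 8 and returns at 15. Hydroboration–oxidation of the vinyl group of 8 (9-borabicyclo[3.3.1]nonane, THF; then H2O2, NaOH) gives (1S,2S)-2-[(tert-butyldimethylsilyloxy)methyl]-1-[3-methoxy-4-(triisopropylsilyloxy)phenyl]butane-1,4-diol F1. Oxidative lactonisation (2,2,6,6-tetramethylpiperidin-1-oxyl, PhI(OAc)2, CH2Cl2) gives the cis-4,5-disubstituted (4S,5S)-4-[(tert-butyldimethylsilyloxy)methyl]-5-[3-methoxy-4-(triisopropylsilyloxy)phenyl]oxolan-2-one F2. Separately, aldehyde 2 is reduced (NaBH4, MeOH) to [3-methoxy-4-(triisopropylsilyloxy)phenyl]methanol F3 and converted by the Appel reaction (CBr4, PPh3) into [4-(bromomethyl)-2-methoxyphenoxy]triisopropylsilane F4. The lithium enolate of F2 (LiN(SiMe3)2, THF, −78 °C) should be alkylated by F4 on the face opposite the neighbouring silyloxymethyl group to give the trans lactone (3R,4S,5S)-4-[(tert-butyldimethylsilyloxy)methyl]-5-[3-methoxy-4-(triisopropylsilyloxy)phenyl]-3-{[3-methoxy-4-(triisopropylsilyloxy)phenyl]methyl}oxolan-2-one F5. Reduction with iBu2AlH (CH2Cl2, −78 °C) gives lactol 15.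

Step 3. The electron-rich aldehyde may add sluggishly to the hindered (Z)-reagent, or the acid may discriminate the aldehyde faces poorly, so that enantiomeric purity is lost. The fallback sets out from 2 and 5 and returns at 8. Without catalyst (toluene, 60 °C; then H2O2, NaOH) the closed transition state should still give the syn diastereomer, as racemic syn-2-ethenyl-1-[3-methoxy-4-(triisopropylsilyloxy)phenyl]propane-1,3-diol F6. Primary silylation as in step 4 gives racemic syn-2-[(tert-butyldimethylsilyloxy)methyl]-1-[3-methoxy-4-(triisopropylsilyloxy)phenyl]but-3-en-1-ol F7. Esterification with (S)-2-methoxy-2-phenylacetic acid (dicyclohexylcarbodiimide, 4-(dimethylamino)pyridine, CH2Cl2) gives two diastereomers to be separated by chromatography: the (1S,2S)-alcohol (S)-2-methoxy-2-phenylacetate F8 and the (1R,2R)-alcohol (S)-2-methoxy-2-phenylacetate F9. Cleavage of F8 with iBu2AlH (CH2Cl2, −78 °C) returns 8.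

Step 6. β-Hydride elimination toward C3, or migration of a palladium hydride along the chain, may move the alkene out of conjugation and erase the C3 stereocentre; the hindered alkene may also insert too slowly. The fallback sets out from 8 and returns at 11. Wittig methylenation of 2 (Ph3PCH3Br, KOtBu, THF) gives 3-methoxy-4-(triisopropylsilyloxy)styrene F10. Cross-metathesis of 8 with an excess of F10, using the second-generation Grubbs catalyst RuCl2(=CHPh)(PCy3)(H2IMes) in CH2Cl2 at 40 °C, should give the E-styrene 11 without any metal hydride at C3.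

**Further compounds**

F1 | step 7 | (1S,2S)-2-[(tert-butyldimethylsilyloxy)methyl]-1-[3-methoxy-4-(triisopropylsilyloxy)phenyl]butane-1,4-diol | OCC[C@@H](CO[Si](C)(C)C(C)(C)C)[C@H](O)c1ccc(O[Si](C(C)C)(C(C)C)C(C)C)c(OC)c1
F2 | step 7 | (4S,5S)-4-[(tert-butyldimethylsilyloxy)methyl]-5-[3-methoxy-4-(triisopropylsilyloxy)phenyl]oxolan-2-one | O=C1C[C@@H](CO[Si](C)(C)C(C)(C)C)[C@@H](c2ccc(O[Si](C(C)C)(C(C)C)C(C)C)c(OC)c2)O1
F3 | step 7 | [3-methoxy-4-(triisopropylsilyloxy)phenyl]methanol | COc1cc(CO)ccc1O[Si](C(C)C)(C(C)C)C(C)C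
F4 | step 7 | [4-(bromomethyl)-2-methoxyphenoxy]triisopropylsilane | COc1cc(CBr)ccc1O[Si](C(C)C)(C(C)C)C(C)C
F5 | step 7 | (3R,4S,5S)-4-[(tert-butyldimethylsilyloxy)methyl]-5-[3-methoxy-4-(triisopropylsilyloxy)phenyl]-3-{[3-methoxy-4-(triisopropylsilyloxy)phenyl]methyl}oxolan-2-one | O=C1[C@H](Cc2ccc(O[Si](C(C)C)(C(C)C)C(C)C)c(OC)c2)[C@@H](CO[Si](C)(C)C(C)(C)C)[C@@H](c2ccc(O[Si](C(C)C)(C(C)C)C(C)C)c(OC)c2)O1
F6 | step 3 | racemic syn-2-ethenyl-1-[3-methoxy-4-(triisopropylsilyloxy)phenyl]propane-1,3-diol (both enantiomers written) | C=C[C@@H](CO)[C@H](O)c1ccc(O[Si](C(C)C)(C(C)C)C(C)C)c(OC)c1.C=C[C@H](CO)[C@@H](O)c1ccc(O[Si](C(C)C)(C(C)C)C(C)C)c(OC)c1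
F7 | step 3 | racemic syn-2-[(tert-butyldimethylsilyloxy)methyl]-1-[3-methoxy-4-(triisopropylsilyloxy)phenyl]but-3-en-1-ol (both enantiomers written) | C=C[C@@H](CO[Si](C)(C)C(C)(C)C)[C@H](O)c1ccc(O[Si](C(C)C)(C(C)C)C(C)C)c(OC)c1.C=C[C@H](CO[Si](C)(C)C(C)(C)C)[C@@H](O)c1ccc(O[Si](C(C)C)(C(C)C)C(C)C)c(OC)c1
F8 | step 3 | (1S,2S)-2-[(tert-butyldimethylsilyloxy)methyl]-1-[3-methoxy-4-(triisopropylsilyloxy)phenyl]but-3-en-1-yl (S)-2-methoxy-2-phenylacetate | C=C[C@@H](CO[Si](C)(C)C(C)(C)C)[C@H](OC(=O)[C@@H](OC)c1ccccc1)c1ccc(O[Si](C(C)C)(C(C)C)C(C)C)c(OC)c1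
F9 | step 3 | (1R,2R)-2-[(tert-butyldimethylsilyloxy)methyl]-1-[3-methoxy-4-(triisopropylsilyloxy)phenyl]but-3-en-1-yl (S)-2-methoxy-2-phenylacetate | C=C[C@H](CO[Si](C)(C)C(C)(C)C)[C@@H](OC(=O)[C@@H](OC)c1ccccc1)c1ccc(O[Si](C(C)C)(C(C)C)C(C)C)c(OC)c1
F10 | step 6 | 3-methoxy-4-(triisopropylsilyloxy)styrene | C=Cc1ccc(O[Si](C(C)C)(C(C)C)C(C)C)c(OC)c1
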